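**Retrosynthetic overview**
1. Target 32 ⇐ epoxy alcohol 31 (oxidation) ⇐ allylic alcohol 30 (reagent-controlled epoxidation of C1=C10) ⇐ diene 27 (acetonide → acetates, silyl ether off).
2. Ring A (the ten-membered carbocycle C1–C10) ⇐ 11-membered cyclic sulfone 24 (a 1-thiacycloundecane 1,1-dioxide with S between C4 and C5) by Ramberg–Bäcklund ring contraction; loss of SO2 makes the C4=C5 bond.
3. Feature used: the (Z)-trisubstituted C4=C5 olefin of ring A, flanked by C3H2 and C6H(O). C4 (with its CH3) and C5 can each be an sp3 α-sulfonyl carbon that carries hydrogen, and a cis olefin is the low-strain geometry of a ten-membered ring.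
4. 24 ⇐ acyclic sulfone 19 by ring-closing metathesis (C1=C10, held E by a temporary α-alkylidene-γ-butyrolactone between O8 and C14); 19 ⇐ Evans aldol (C6–C7), thiolate/epoxide coupling (S–C5), allyllithium acylation (C8–C9), Narasaka–Prasad reduction (C8).
5. Order of ring formation: γ-lactone (temporary) → 11-membered thiacycle → lactone opened, dioxane acetal on → ten-membered carbocycle → acetal off → epoxide.

Key step: step 13

**Remarks**
- Locants: target numbering is used for all intermediates. C1 is the epoxide CH, C10 the epoxide carbon bearing C14 (CHO), C9 is CH2, C8 is CH(OAc), C7 is CH(iPr), C6 is CH(OAc), C5=C4 is the olefin (CH3 on C4), C3 and C2 are CH2. In 10–26 the sulfur sits between C4 and C5.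
- Assumption: imide 3 is taken as a catalogue compound (otherwise one step from (R)-4-benzyl-1,3-oxazolidin-2-one and 3-methylbutanoyl chloride). Chloroacetaldehyde 4 is bought as its aqueous solution and used as the dried, freshly distilled monomer.

**Route**

Step 1
Reactants: 1 (R)-hex-5-en-2-ol
Product: 2 S-[(2S)-hex-5-en-2-yl] ethanethioate
Conditions: AcSH, PPh3, DIAD, THF, 0 °C → rt
Reagents that add atoms: thioacetic acid, CC(=O)S
Why: Mitsunobu reaction in which thioacetate displaces the alkoxyphosphonium ion by SN2 with inversion (2R to 2S) while the terminal olefin is inert; this centre (later C4) only keeps the intermediates single diastereomers and is erased in step 13.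

Step 2
Reactants: 3 (4R)-4-benzyl-3-(3-methylbutanoyl)-1,3-oxazolidin-2-one; 4 chloroacetaldehyde
Product: 6 (4R)-4-benzyl-3-[(2R,3R)-4-chloro-3-hydroxy-2-(propan-2-yl)butanoyl]-1,3-oxazolidin-2-one, via dibutylboron Z-enolate 5 (not isolated)
Conditions: Bu2BOTf, Et3N, CH2Cl2, −78 → 0 °C; then 4, −78 → 0 °C; pH 7 buffer, MeOH, 30% H2O2, 0 °C
Reagents that add atoms: none
Why: Evans syn-aldol reaction in which the (Z)-boron enolate 5 adds through a closed chair transition state on the enolate face away from the benzyl group, which sets C7 and C6 together (syn, both R in 6) under auxiliary control.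

Step 3
Reactants: 6 (4R)-4-benzyl-3-[(2R,3R)-4-chloro-3-hydroxy-2-(propan-2-yl)butanoyl]-1,3-oxazolidin-2-one
Product: 7 (2R,3R)-4-chloro-3-hydroxy-N-methoxy-N-methyl-2-(propan-2-yl)butanamide
Conditions: MeNHOMe·HCl, AlMe3, CH2Cl2, −20 → 0 °C; aq. potassium sodium tartrate
Reagents that add atoms: N,O-dimethylhydroxylamine hydrochloride, CNOC.Cl
Why: Weinreb amidation by the aluminium amide made in the flask, assisted by the free β-hydroxyl group, exchanges the auxiliary without touching C6, C7 or the primary chloride.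

Step 4
Reactants: 2 S-[(2S)-hex-5-en-2-yl] ethanethioate; 7 (2R,3R)-4-chloro-3-hydroxy-N-methoxy-N-methyl-2-(propan-2-yl)butanamide
Product: 10 (2R,3R)-4-{[(2S)-hex-5-en-2-yl]sulfanyl}-3-hydroxy-N-methoxy-N-methyl-2-(propan-2-yl)butanamide, via hexenethiol 8 (not isolated), via epoxy amide 9 (not isolated)
Conditions: K2CO3, MeOH (degassed), 0 °C → rt
Reagents that add atoms: none
Why: Methanolysis of the thioacetate frees thiolate 8, the chlorohydrin closes to the terminal epoxide 9, and SN2 opening at its CH2 terminus (thiol–epoxide opening) forms the S–C5 bond without touching C6.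

Step 5
Reactants: 10 (2R,3R)-4-{[(2S)-hex-5-en-2-yl]sulfanyl}-3-hydroxy-N-methoxy-N-methyl-2-(propan-2-yl)butanamide; 11 2-methylprop-2-en-1-ol
Product: 13 (5R,6R)-7-{[(2S)-hex-5-en-2-yl]sulfanyl}-1,6-dihydroxy-2-methylidene-5-(propan-2-yl)heptan-4-one, via dilithio reagent 12 (not isolated)
Conditions: 11, n-BuLi (2 equiv per 11), TMEDA, Et2O/hexane, 0 °C → rt (12, 3.3 equiv); then 10, THF, −78 → −40 °C; cold aq. NH4Cl
Reagents that add atoms: none
Why: Acylation of an allyllithium by a Weinreb amide, in which the chelated tetrahedral adduct survives until the cold quench so that single addition gives the β,γ-unsaturated ketone carrying C9, C10, C14 and the future C1 methylene; the allyl anion is symmetric, so there is no regiochemical issue.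

Step 6
Reactants: 13 (5R,6R)-7-{[(2S)-hex-5-en-2-yl]sulfanyl}-1,6-dihydroxy-2-methylidene-5-(propan-2-yl)heptan-4-one
Product: 15 (4R,5S,6R)-7-{[(2S)-hex-5-en-2-yl]sulfanyl}-2-methylidene-5-(propan-2-yl)heptane-1,4,6-triol, via boron chelate 14 (not isolated)
Conditions: Et2BOMe, THF/MeOH (4:1), −78 °C; NaBH4, −78 °C; AcOH, then MeOH co-evaporation
Reagents that add atoms: none
Why: Narasaka–Prasad reduction in which boron ties the C6 oxygen and the C8 ketone into a six-membered chelate and external hydride adds axially, anti to the axial isopropyl group, which sets C8 1,3-syn to C6 (all-syn C6/C7/C8); the non-oxidative work-up spares the sulfide.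

Step 7
Reactants: 15 (4R,5S,6R)-7-{[(2S)-hex-5-en-2-yl]sulfanyl}-2-methylidene-5-(propan-2-yl)heptane-1,4,6-triol
Product: 17 (5R)-5-[(2R,3R)-1-{[(2S)-hex-5-en-2-yl]sulfanyl}-2-hydroxy-4-methylpentan-3-yl]-3-methylideneoxolan-2-one, via lactol 16 (not isolated)
Conditions: activated MnO2 (excess), CH2Cl2, rt
Reagents that add atoms: none
Why: Oxidative lactonisation in which MnO2 oxidises only the primary allylic alcohol, the γ-hydroxy enal closes with the C8 hydroxyl to the five-membered lactol 16, and this is oxidised on to the α-methylene-γ-butyrolactone while the sulfide and the non-allylic C6 alcohol stay untouched.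

Step 8
Reactants: 17 (5R)-5-[(2R,3R)-1-{[(2S)-hex-5-en-2-yl]sulfanyl}-2-hydroxy-4-methylpentan-3-yl]-3-methylideneoxolan-2-one
Product: 19 (5R)-5-[(2R,3R)-1-{[(2S)-hex-5-en-2-yl]sulfonyl}-2-hydroxy-4-methylpentan-3-yl]-3-methylideneoxolan-2-one, via sulfoxide 18 (not isolated)
Conditions: (NH4)6Mo7O24·4H2O (cat.), 30% aq. H2O2, EtOH, 0 °C → rt
Reagents that add atoms: hydrogen peroxide, OO
Why: Molybdate-catalysed sulfide oxidation runs through sulfoxide 18 to the sulfone without epoxidising the terminal olefin or the electron-poor exocyclic olefin, and the sulfone no longer binds the ruthenium catalyst of step 9.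

Step 9
Reactants: 19 (5R)-5-[(2R,3R)-1-{[(2S)-hex-5-en-2-yl]sulfonyl}-2-hydroxy-4-methylpentan-3-yl]-3-methylideneoxolan-2-one
Product: 20 bicyclic sulfone lactone [11-membered ring S(O2)–C5–C6(OH)–C7(iPr)–C8–C9–C10=C1–C2–C3–C4(CH3); γ-lactone C8–O–C14(=O)–C10; 1(10)E; (4S,6R,7R,8R)]
Conditions: second-generation Hoveyda–Grubbs catalyst (10 mol %), 2,6-dichloro-1,4-benzoquinone (20 mol %), toluene (1 mM), 80 °C
Reagents that add atoms: none
Why: Ring-closing metathesis between the terminal vinyl group and the acrylate-type 1,1-disubstituted olefin at high dilution closes the 11-membered ring, and the new C1=C10 olefin should form E (C2 anti to the lactone carbonyl and syn to C9) because the other isomer suffers allylic strain with the carbonyl and because E is also the ring-cis geometry.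

Step 10
Reactants: 20 bicyclic sulfone lactone
Product: 22 triol [11-membered cyclic sulfone; CH2OH (C14) on C10; 6,8-diol; 1(10)E; (4S,6R,7S,8R)], via lactol 21 (not isolated)
Conditions: i-Bu2AlH (excess), CH2Cl2, −78 → 0 °C; aq. potassium sodium tartrate
Reagents that add atoms: none
Why: DIBAL-H 1,2-reduction of the unsaturated lactone through lactol 21 gives the allylic 1,4-diol with the olefin geometry kept, while the sulfone is inert.

Step 11
Reactants: 22 triol
Product: 23 14-O-tert-butyldiphenylsilyl ether of 22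
Conditions: TBDPSCl (1.05 equiv), imidazole, CH2Cl2, 0 °C
Reagents that add atoms: tert-butyl(chloro)diphenylsilane, CC(C)(C)[Si](Cl)(c1ccccc1)c1ccccc1
Why: Silylation of the primary allylic alcohol is much faster than that of the two hindered secondary alcohols (steric selectivity).

Step 12
Reactants: 23 14-O-TBDPS ether
Product: 24 6,8-O-isopropylidene acetal of 23 [(4S,6R,7S,8R); 1(10)E]
Conditions: 2,2-dimethoxypropane, PPTS (cat.), CH2Cl2, rt
Reagents that add atoms: 2,2-dimethoxypropane, COC(C)(C)OC
Why: Acetal formation on the syn-1,3-diol gives the chair dioxane with C5 and C9 equatorial and removes the free C6 alkoxide that would attack an α-halo sulfone in step 13.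

Step 13
Reactants: 24 6,8-O-isopropylidene 14-O-TBDPS cyclic sulfone
Product: 27 (1(10)E,4Z,6S,7S,8R)-cyclodeca-1(10),4-diene [6,8-O-isopropylidene; CH2OTBDPS on C10; CH3 on C4; iPr on C7], via bromo sulfone 25 (not isolated), via episulfone 26 (not isolated)
Conditions: KOH/Al2O3, CBr2F2, t-BuOH/CH2Cl2, 0 °C → rt
Reagents that add atoms: none
Why: Ramberg–Bäcklund reaction in its in-situ halogenative form: KOH deprotonates an α-sulfonyl carbon of 24, the carbanion takes bromine from CBr2F2 to give 25, deprotonation at the other α-carbon is followed by intramolecular displacement of bromide to episulfone 26, and 26 loses SO2 in a stereospecific cheletropic step. The closest known reaction type is the Ramberg–Bäcklund contraction of medium- and large-ring cyclic sulfones to cycloalkenes. The only ring closed is the transient thiirane dioxide (3-exo-tet), and the C4–C5 bond made there turns the 11-membered thiacycle into the ten-membered carbocycle (ring A) by loss of one ring atom. No new stereocentre remains; the olefin geometry follows from the ring fusion of the episulfone, and the Z (ring-cis) olefin is expected because a trans-fused episulfone and a trans-cyclodecene are both more strained and because hydroxide conditions favour the kinetic cis-episulfone. The step needs halogenation and 1,3-elimination to win over E1cB loss of the C6 oxygen and over any reaction at the C1(10) olefin: the C6 oxygen is a poor, ring-held acetal leaving group, the substrate has no other acidic C–H, the C4 stereocentre is deliberately sacrificed, and CBr2F2 on KOH/Al2O3 avoids the dichlorocarbene that CCl4 would add to the olefin.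

Step 14
Reactants: 27 acetonide diene
Product: 28 (1(10)E,4Z,6S,7S,8R)-10-({[tert-butyl(diphenyl)silyl]oxy}methyl)-4-methyl-7-(propan-2-yl)cyclodeca-1(10),4-diene-6,8-diol
Conditions: PPTS (cat.), MeOH, rt → 40 °C
Reagents that add atoms: none
Why: Mild acid-catalysed transacetalisation to methanol removes the isopropylidene group while the TBDPS ether and both olefins remain.

Step 15
Reactants: 28 diol
Product: 29 6,8-di-O-acetate of 28
Conditions: Ac2O, pyridine, DMAP (cat.), CH2Cl2, rt
Reagents that add atoms: acetic anhydride, CC(=O)OC(C)=O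
Why: DMAP-catalysed acylation puts both acetates on the secondary alcohols while C14 is blocked as its silyl ether.

Step 16
Reactants: 29 diacetate silyl ether
Product: 30 (1(10)E,4Z,6S,7S,8R)-10-(hydroxymethyl)-4-methyl-7-(propan-2-yl)cyclodeca-1(10),4-diene-6,8-diyl diacetate
Conditions: Bu4NF, AcOH (1:1), THF, 0 °C → rt
Reagents that add atoms: none
Why: Fluoride cleaves the Si–O bond, and the acetic acid buffer keeps the alkoxide from moving or cleaving the acetates.

Step 17
Reactants: 30 allylic alcohol
Product: 31 (1R,6S,7S,8R,10R,4Z)-1,10-epoxy-10-(hydroxymethyl)-4-methyl-7-(propan-2-yl)cyclodec-4-ene-6,8-diyl diacetate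
Conditions: Ti(OiPr)4 (20 mol %), D-(−)-diethyl tartrate (24 mol %), t-BuOOH (anhydrous, in decane), 4 Å molecular sieves, CH2Cl2, −20 °C
Reagents that add atoms: tert-butyl hydroperoxide, CC(C)(C)OO
Why: Sharpless asymmetric epoxidation, in which only the C1(10) olefin carries the allylic hydroxyl that binds titanium (so the C4 olefin is untouched) and the D-(−)-tartrate ligand delivers oxygen to the face that gives C1 (R) and C10 (R in 31), with syn addition keeping C2 and C9 cis.

Step 18
Reactants: 31 epoxy alcohol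
Product: 32 (1R,6S,7S,8R,10S,4Z)-1,10-epoxy-10-formyl-4-methyl-7-(propan-2-yl)cyclodec-4-ene-6,8-diyl diacetate (CNP0145766.3)
Conditions: Dess–Martin periodinane, NaHCO3, CH2Cl2, 0 °C → rt
Reagents that add atoms: none
Why: Dess–Martin oxidation of the primary epoxy alcohol under buffered conditions gives the aldehyde, and C10 is quaternary so it cannot epimerise (the descriptor changes from R to S only through the priority change).

**Compound list**
1 | (R)-hex-5-en-2-ol | C[C@@H](O)CCC=C | starting material
2 | S-[(2S)-hex-5-en-2-yl] ethanethioate | C[C@H](SC(C)=O)CCC=C | intermediate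
3 | (4R)-4-benzyl-3-(3-methylbutanoyl)-1,3-oxazolidin-2-one | CC(C)CC(=O)N1[C@H](Cc2ccccc2)COC1=O | starting material
4 | chloroacetaldehyde | ClCC=O | starting material
5 | dibutylboron (Z)-enolate of 3 | CCCCB(CCCC)O/C(=C\C(C)C)N1[C@H](Cc2ccccc2)COC1=O | intermediate (not isolated)
6 | (4R)-4-benzyl-3-[(2R,3R)-4-chloro-3-hydroxy-2-(propan-2-yl)butanoyl]-1,3-oxazolidin-2-one | O=C(N1[C@H](Cc2ccccc2)COC1=O)[C@H](C(C)C)[C@@H](O)CCl | intermediate
7 | (2R,3R)-4-chloro-3-hydroxy-N-methoxy-N-methyl-2-(propan-2-yl)butanamide | CON(C)C(=O)[C@H](C(C)C)[C@@H](O)CCl | intermediate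
8 | (2S)-hex-5-ene-2-thiol (present as its potassium thiolate) | C[C@H](S)CCC=C | intermediate (not isolated)
9 | (2R)-N-methoxy-N,3-dimethyl-2-[(2R)-oxiran-2-yl]butanamide | CON(C)C(=O)[C@H](C(C)C)[C@@H]1CO1 | intermediate (not isolated)
10 | (2R,3R)-4-{[(2S)-hex-5-en-2-yl]sulfanyl}-3-hydroxy-N-methoxy-N-methyl-2-(propan-2-yl)butanamide | CON(C)C(=O)[C@H](C(C)C)[C@@H](O)CS[C@@H](C)CCC=C | intermediate
11 | 2-methylprop-2-en-1-ol | CC(=C)CO | starting material
12 | dilithiated 2-methylprop-2-en-1-ol (O,C-dianion) | [Li]CC(=C)CO[Li] | intermediate (not isolated)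
13 | (5R,6R)-7-{[(2S)-hex-5-en-2-yl]sulfanyl}-1,6-dihydroxy-2-methylidene-5-(propan-2-yl)heptan-4-one | C=C(CO)CC(=O)[C@H](C(C)C)[C@@H](O)CS[C@@H](C)CCC=C | intermediate
14 | O6-diethylboryl chelate of 13 | C=C(CO)CC(=O)[C@H](C(C)C)[C@@H](OB(CC)CC)CS[C@@H](C)CCC=C | intermediate (not isolated)
15 | (4R,5S,6R)-7-{[(2S)-hex-5-en-2-yl]sulfanyl}-2-methylidene-5-(propan-2-yl)heptane-1,4,6-triol | C=C(CO)C[C@@H](O)[C@H](C(C)C)[C@@H](O)CS[C@@H](C)CCC=C | intermediate
16 | lactol of 15 (2-hydroxy-3-methylideneoxolane; mixture at the lactol carbon) | C=C1C[C@@H](OC1O)[C@H](C(C)C)[C@@H](O)CS[C@@H](C)CCC=C | intermediate (not isolated)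
17 | (5R)-5-[(2R,3R)-1-{[(2S)-hex-5-en-2-yl]sulfanyl}-2-hydroxy-4-methylpentan-3-yl]-3-methylideneoxolan-2-one | C=C1C[C@@H](OC1=O)[C@H](C(C)C)[C@@H](O)CS[C@@H](C)CCC=C | intermediate
18 | sulfoxide of 17 (mixture at sulfur) | C=C1C[C@@H](OC1=O)[C@H](C(C)C)[C@@H](O)CS(=O)[C@@H](C)CCC=C | intermediate (not isolated)
19 | (5R)-5-[(2R,3R)-1-{[(2S)-hex-5-en-2-yl]sulfonyl}-2-hydroxy-4-methylpentan-3-yl]-3-methylideneoxolan-2-one | C=C1C[C@@H](OC1=O)[C@H](C(C)C)[C@@H](O)CS(=O)(=O)[C@@H](C)CCC=C | intermediate
20 | bicyclic sulfone lactone: 11-membered cyclic sulfone fused to the (E)-α-alkylidene-γ-butyrolactone; (4S,6R,7R,8R) | O[C@H]1CS(=O)(=O)[C@@H](C)CC/C=C2\C[C@@H](OC2=O)[C@@H]1C(C)C | intermediate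
21 | lactol of 20 (mixture at the lactol carbon) | O[C@H]1CS(=O)(=O)[C@@H](C)CC/C=C2\C[C@@H](OC2O)[C@@H]1C(C)C | intermediate (not isolated)
22 | triol: 11-membered cyclic sulfone with CH2OH on C10 and 6,8-diol; 1(10)E; (4S,6R,7S,8R) | O[C@H]1CS(=O)(=O)[C@@H](C)CC/C=C(/CO)C[C@@H](O)[C@@H]1C(C)C | intermediate
23 | 14-O-TBDPS ether of 22 | O[C@H]1CS(=O)(=O)[C@@H](C)CC/C=C(/CO[Si](c2ccccc2)(c2ccccc2)C(C)(C)C)C[C@@H](O)[C@@H]1C(C)C | intermediate
24 | 6,8-O-isopropylidene acetal of 23; (4S,6R,7S,8R) | CC1(C)O[C@H]2CS(=O)(=O)[C@@H](C)CC/C=C(/CO[Si](c3ccccc3)(c3ccccc3)C(C)(C)C)C[C@@H](O1)[C@@H]2C(C)C | intermediate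
25 | 5-bromo derivative of 24 (configuration at C5 not defined) | CC1(C)O[C@H]2C(Br)S(=O)(=O)[C@@H](C)CC/C=C(/CO[Si](c3ccccc3)(c3ccccc3)C(C)(C)C)C[C@@H](O1)[C@@H]2C(C)C | intermediate (not isolated)
26 | cis-fused episulfone (thiirane 1,1-dioxide across C4–C5; face not defined) | CC1(C)O[C@H]2C3C(C)(CC/C=C(/CO[Si](c4ccccc4)(c4ccccc4)C(C)(C)C)C[C@@H](O1)[C@@H]2C(C)C)S3(=O)=O | intermediate (not isolated)
27 | (1(10)E,4Z,6S,7S,8R)-cyclodeca-1(10),4-diene: 6,8-O-isopropylidene, CH2OTBDPS on C10 | CC1(C)O[C@H]2/C=C(/C)CC/C=C(/CO[Si](c3ccccc3)(c3ccccc3)C(C)(C)C)C[C@@H](O1)[C@@H]2C(C)C | intermediate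
28 | (1(10)E,4Z,6S,7S,8R)-10-({[tert-butyl(diphenyl)silyl]oxy}methyl)-4-methyl-7-(propan-2-yl)cyclodeca-1(10),4-diene-6,8-diol | O[C@H]1/C=C(/C)CC/C=C(/CO[Si](c2ccccc2)(c2ccccc2)C(C)(C)C)C[C@@H](O)[C@@H]1C(C)C | intermediate
29 | 6,8-di-O-acetate of 28 | CC(=O)O[C@H]1/C=C(/C)CC/C=C(/CO[Si](c2ccccc2)(c2ccccc2)C(C)(C)C)C[C@@H](OC(C)=O)[C@@H]1C(C)C | intermediate
30 | (1(10)E,4Z,6S,7S,8R)-10-(hydroxymethyl)-4-methyl-7-(propan-2-yl)cyclodeca-1(10),4-diene-6,8-diyl diacetate | CC(=O)O[C@H]1/C=C(/C)CC/C=C(/CO)C[C@@H](OC(C)=O)[C@@H]1C(C)C | intermediate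
31 | (1R,6S,7S,8R,10R,4Z)-1,10-epoxy-10-(hydroxymethyl)-4-methyl-7-(propan-2-yl)cyclodec-4-ene-6,8-diyl diacetate | CC(=O)O[C@H]1/C=C(/C)CC[C@H]2O[C@@]2(CO)C[C@@H](OC(C)=O)[C@@H]1C(C)C | intermediate
32 | (1R,6S,7S,8R,10S,4Z)-1,10-epoxy-10-formyl-4-methyl-7-(propan-2-yl)cyclodec-4-ene-6,8-diyl diacetate (CNP0145766.3) | CC(=O)O[C@H]1/C=C(/C)CC[C@H]2O[C@@]2(C=O)C[C@@H](OC(C)=O)[C@@H]1C(C)C | target

**Step count and risks**

Total step count: 18. Longest linear sequence: 17 steps (3 and 4 → 32 through steps 2–18); the branch 1 → 2 (step 1) joins in step 4.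

Steps most likely to fail:

1. Step 13 (ring contraction). What may go wrong: after deprotonation at C5 the carbanion may expel the C6 acetal oxygen (E1cB opening of the dioxane), or it may be brominated a second time faster than the hindered C4–H is removed, so that episulfone formation is outrun. Fallback, from 24 back to 27: halogenation is separated from the contraction. Sulfone 24 is deprotonated at C5 with LiN(SiMe3)2 in THF at −78 °C and quenched with C2Cl6 to give the isolated 5-chloro sulfone F1. KOtBu in THF at −78 → 0 °C then removes the C4 hydrogen, whose carbanion has no β-leaving group. That carbanion displaces chloride to the episulfone, which loses SO2 and returns 27.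

2. Step 9 (macrocyclic metathesis). What may go wrong: the terminal vinyl group may oligomerise between molecules while the hindered 1,1-disubstituted olefin fails to turn over, because the five-membered lactone holds C9 and C10 rigidly away from the C1 terminus. Fallback, from 19 back to 24: the ring is closed on an open-chain acrylate with the syn-acetonide as turn element. Lactone 19 is opened and trapped with 2,2-dimethoxypropane, MeOH and camphorsulfonic acid to give the methyl 2-methylidene ester acetonide F2. Metathesis with the same catalyst should give the 11-membered (E)-enoate F3, by the same allylic-strain argument. DIBAL-H reduction gives the allylic alcohol F4, and TBDPSCl/imidazole gives 24.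

3. Step 5 (dianion acylation). What may go wrong: the strongly basic dianion may act as a base (retro-aldol of the lithium aldolate, enolisation), or the β,γ-unsaturated ketone may slip into conjugation on work-up. Fallback, from 10 back to 15: a protected, less basic nucleophile is used. tert-Butyl{[2-(chloromethyl)prop-2-en-1-yl]oxy}dimethylsilane and Mg in THF give the Grignard reagent F5, which adds to 10 at −78 °C to give the silyl ether ketone F6. Narasaka–Prasad reduction as in step 6 gives the syn,syn-diol F7, and Bu4NF in THF frees the primary alcohol to return 15.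

**Further compounds**
F1 | step 13 | 5-chloro derivative of 24 (configuration at C5 not defined) | CC1(C)O[C@H]2C(Cl)S(=O)(=O)[C@@H](C)CC/C=C(/CO[Si](c3ccccc3)(c3ccccc3)C(C)(C)C)C[C@@H](O1)[C@@H]2C(C)C
F2 | step 9 | methyl 2-methylidene ester 6,8-O-isopropylidene acetal derived from 19 (acyclic sulfone diene) | CC1(C)O[C@@H](CS(=O)(=O)[C@@H](C)CCC=C)[C@@H](C(C)C)[C@@H](CC(=C)C(=O)OC)O1
F3 | step 9 | 11-membered cyclic sulfone with (E)-methyl enoate (C14) on C10 and 6,8-O-isopropylidene acetal | CC1(C)O[C@H]2CS(=O)(=O)[C@@H](C)CC/C=C(/C(=O)OC)C[C@@H](O1)[C@@H]2C(C)C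
F4 | step 9 | allylic alcohol: 24 without the silyl group | CC1(C)O[C@H]2CS(=O)(=O)[C@@H](C)CC/C=C(/CO)C[C@@H](O1)[C@@H]2C(C)C
F5 | step 5 | [2-({[tert-butyl(dimethyl)silyl]oxy}methyl)prop-2-en-1-yl]magnesium chloride | CC(C)(C)[Si](C)(C)OCC(=C)C[Mg]Cl
F6 | step 5 | 1-O-tert-butyldimethylsilyl ether of ketone 13 | CC(C)(C)[Si](C)(C)OCC(=C)CC(=O)[C@H](C(C)C)[C@@H](O)CS[C@@H](C)CCC=C
F7 | step 5 | 1-O-tert-butyldimethylsilyl ether of triol 15 | CC(C)(C)[Si](C)(C)OCC(=C)C[C@@H](O)[C@H](C(C)C)[C@@H](O)CS[C@@H](C)CCC=C
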